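## Structural features

Target 30 is an acyclic C15 chain (C1–C15) that ends in a five-membered lactone, ring A (C11, C12, C13, the ring oxygen and the carbonyl carbon C18). Ring A is joined to the chain through the exocyclic E C10=C11 alkene and carries a 2-methylpropenyl group (C14=C15) on C13. The chain holds a Z C2=C3 and an E C6=C7 trisubstituted alkene, an angelate on the C1 oxygen and an acetate on the 8S carbinol. The 12S hydroxyl and the 13R lactone oxygen sit on adjacent carbons and are trans on ring A, which is the anti relationship in the open chain; C8 stands alone, separated from C12 by C9–C11. The fragile groups are the angelate (Z to E isomerisation to the tiglate whenever its acyl carbon is activated), the two allylic esters (ionised by zerovalent palladium and by Lewis acids) and the β-hydroxy-α-alkylidene lactone (a Michael acceptor that can eliminate or open under base). The real difficulty is threefold: three hydroxyls must end in three different states (angelate, acetate, free) beside a fourth oxygen locked in the lactone, the alkylidene must be E, and the C12/C13 pair must be set in absolute terms at a distance from C8. The key step exploits the position of the C12–C13 bond between C11, which can be an alkyne carbon, and C14, which can be a vinyl carbon: this is what a γ-heteroatom-substituted allyl-transfer reagent leaves on adding to an ynal, and with silicon as the heteroatom C13 arrives masked while C12 arrives free.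

## Logic of the disconnections

30 ⇒ 28 + 29. The O–acyl bond at C1 is cut last in the forward sense, because the Z enoate is the group most easily isomerised and neither allylic ester would survive the organolithium and palladium chemistry used earlier. This leaves a diol whose only unhindered hydroxyl is the primary allylic one. The forward step must be primary-selective and must use the carboxylate as nucleophile, so that the acyl carbon is never activated.

28 ⇒ 27 ⇒ 26 ⇒ 25. The acetate O–acyl bond at C8 is cut and the three hydroxyls are returned to three silyl ethers of graded lability (C8 triethylsilyl; C1 primary and C12 secondary tert-butyldimethylsilyl). The gain is an intermediate that carries ethers only. The demand is that dilute acid frees C8 alone and that fluoride then frees C1 and C12 without touching the acetate or the lactone.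

25 ⇒ 24. The C14=C15 double bond is cut to a vinyl group, because a vinyl group is exactly what an allyl-transfer reagent leaves on C13. The C13 side chain becomes the simplest possible alkene. The forward metathesis must touch only the monosubstituted alkene, so it is placed after the alkyne has been consumed and when every other alkene is trisubstituted.

24 ⇒ 23. The C11–C18 and C18–O(C13) bonds are cut and C18 is removed as carbon monoxide. Ring A and the stereodefined C10=C11 alkene both collapse into an alkyne and a homopropargylic alcohol. The forward cyclocarbonylation must add syn across the alkyne to give the E alkylidene, and only the C13 hydroxyl may be free; C8 is also homopropargylic and must stay masked.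

23 ⇒ 21 ⇒ 20. The C13–O bond is traced back to a C13–Si bond (oxidation with retention) and the C12 silyl ether to the free hydroxyl. This turns the differentiated anti diol into a β-hydroxy allylsilane, the retron of a γ-silylallylboration. The oxidation must spare three alkenes, an alkyne and the silyl ethers and must not trigger Peterson elimination, hence the C12 silylation beforehand and a furyl group on silicon that mild acid can cleave.

20 ⇒ 11 + 18. The C12–C13 bond is cut. One step then makes one C–C bond and both stereocentres, and divides the molecule into a C1–C12 ynal and a three-carbon reagent. The forward step needs catalyst control of the C12 face, E geometry in 18 for the anti relationship, and 1,2-addition to the ynal.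

11 ⇒ 8 ⇒ 7. The C11–C12 bond is cut to a terminal alkyne and a one-carbon formyl donor, and the C8 silyl ether to the alcohol. The precursor becomes a simple homopropargylic alcohol. The C8 protecting group must resist butyllithium and yet be the most acid-labile ether later.

7 ⇒ 4 + 5. The C8–C9 bond is cut. This sets the isolated 8S centre by catalyst control while it delivers the three carbons C9–C11 as an alkyne. The forward step must transfer the propargyl unit with allenyl-to-propargyl transposition and control the face of an α-branched enal.

4 ⇒ 3 ⇒ 2 ⇒ 1. The C8 oxidation level is traced back to the E methyl group of the terminal isopropylidene of 1. C1–C8 with both trisubstituted alkenes (2Z, 6E) then come ready-made. The allylic oxidation must be site-selective for the distal alkene and E-selective, which the C1 silyl ether helps by deactivating C2=C3.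

18 ⇒ 15 ⇒ 12 + 13. The C–B bond and the Si–furyl bond are cut. The reagent is reduced to two commercial compounds. The forward borylation must occur at the carbon remote from silicon and give the E vinylsilane, and the metalation must not touch the furan.

## Other disconnections considered

Alternative 1: The cut is C8–C9. In the forward sense the angelate-bearing enal A1 (C1–C8) would be activated by SiCl4 with a chiral bisphosphoramide and attacked by the terminal carbon of the silyl dienol ether A2 (ring A with C9, C10 and C18), giving A3 with the 8S carbinol and the E alkylidene.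
- In its favour: it is the most convergent cut, the angelate is in place before the union, and C8 emerges as the only free hydroxyl. After the union only acetylation and desilylation remain, against eight steps after the chosen key step; on post-coupling step economy and on avoiding a late chemoselective esterification it is the better plan.
- Against it: A2 already contains the anti C12/C13 pair, so the hardest stereochemical problem is moved into a fragment and not solved. Forming A2 places the C12 silyloxy group β to the enolate carbon C11, so loss of silanolate to a butenolide is a real risk. The open transition state leaves both the C8 face of a hindered α-branched enal and the C10=C11 geometry to the chiral Lewis base and to dienolate conformation, whereas the chosen plan uses a closed chair and a syn addition. SiCl4 is a strong Lewis acid and chloride source beside an allylic angelate.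
- Overall: shorter after the union, equal in using catalyst control at C8, weaker in mechanistic security and in what it leaves unsolved.

Alternative 2: The cut is C11–C12. The (Z)-iodoalkene A4 (C1–C11 and C18, both esters present) would be converted with CrCl2 and catalytic NiCl2 into its vinylchromium species and added to the (R)-α-silyloxy aldehyde A5 (Nozaki–Hiyama–Kishi reaction), giving A6; PMB removal, desilylation and oxidation of C18 with lactonisation would follow.
- In its favour: the organochromium reagent tolerates both esters, so no late acylation is needed, and here the alternative is better than the chosen plan. The alkene geometry is carried over from A4 with retention, which equals the reliability of the syn carbonylation.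
- Against it: C12 is set only by 1,2-induction from C13 (Felkin–Anh), which is usually modest for such additions, against reagent control through a chair in the chosen plan. A5 is an α-oxygenated β,γ-unsaturated aldehyde, prone to epimerisation and to conjugation. A4 requires a stereodefined trisubstituted iodoalkene next to an allylic acetate. The final oxidation must raise the allylic C18 ether to the lactone carbonyl beside a free C12 hydroxyl and two esters. Chromium is used in stoichiometric amount.
- Overall: fewer steps after the union, but each fragment needs its own asymmetric synthesis, so the total is unlikely to be lower.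

Alternative 3: The cut is C5–C6. The (Z)-dienyl silyl ether A7 would be hydroborated with 9-BBN at its terminal alkene to the borane A8 (boron on C5), which would couple under PdCl2(dppf) and aqueous base with the (E)-iodoalkene A9 (C6–C15 with ring A complete), giving A10 (B-alkyl Suzuki–Miyaura coupling).
- In its favour: the coupling is mechanistically very dependable and keeps both alkene geometries, and on the reliability of the bond-forming event itself it is the equal or the better of an asymmetric allylboration. A10 is identical in structure with 25, so the last four steps would be shared.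
- Against it: the bond made is purely constitutional. It gives up the advantage that C1–C8 with both trisubstituted alkenes are available in 1, and A7 and A9 must each be built with geometric control. A9 still contains C8, C12, C13 and the alkylidene, which would most sensibly be made by the chemistry of the chosen plan anyway. The alkylidene lactone must survive aqueous base and palladium hydride species.
- Overall: equal end-game, more steps in total, and no stereochemical problem solved by the key step.

Key step: step 9

Remark on the chemistry: the atoms are numbered C1 (angelate-bearing CH2) to C15 along the chain, with C18 the lactone carbonyl. The descriptors 8S, 12S and 13R apply to every intermediate, because the substituent priorities at these centres do not change along the route. The facial preference of the binaphthyl phosphoric acids is taken from the accepted transition-state model ((R)-acid: Re face of the aldehyde). The configurations of 7 and 20 are to be checked by Mosher ester analysis, and the mirror-image acid used if the sense proves opposite.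

## Route

Step 1
Reactants: 1 nerol
Product: 2 neryl tert-butyldimethylsilyl ether
Conditions: TBSCl, imidazole, DMF, 0 °C → rt
Reagents that add atoms: tert-butyldimethylsilyl chloride, CC(C)(C)[Si](C)(C)Cl
Why: Standard silyl ether formation at a primary allylic alcohol; the 2Z alkene is untouched and the allylic oxygen later deactivates C2=C3 towards the allylic oxidation.

Step 2
Reactants: 2 neryl tert-butyldimethylsilyl ether
Product: 3 (2E,6Z)-8-(tert-butyldimethylsilyloxy)-2,6-dimethylocta-2,6-dien-1-ol (the C8 allylic alcohol)
Conditions: SeO2 (cat.), t-BuOOH, salicylic acid (cat.), CH2Cl2, 0 °C → rt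
Reagents that add atoms: tert-butyl hydroperoxide, CC(C)(C)OO; selenium dioxide, O=[Se]=O (catalytic oxygen carrier)
Why: Riley allylic oxidation (ene reaction, then [2,3]-sigmatropic shift) should attack the more electron-rich distal alkene at its E methyl group, so the new CH2OH is trans to C5 (6E); any enal 4 formed by over-oxidation is carried into step 3 together with 3.

Step 3
Reactants: 3 C8 allylic alcohol
Product: 4 (2E,6Z)-8-(tert-butyldimethylsilyloxy)-2,6-dimethylocta-2,6-dienal
Conditions: MnO2, CH2Cl2, rt
Reagents that add atoms: none
Why: Chemoselective oxidation of an allylic alcohol with activated manganese dioxide under neutral conditions, which keeps both alkene geometries and the silyl ether.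

Step 4
Reactants: 4 enal; 5 allenylboronic acid pinacol ester
Product: 7 (4S,5E,9Z)-11-(tert-butyldimethylsilyloxy)-5,9-dimethylundeca-5,9-dien-1-yn-4-ol, via O-pinacolboryl ether 6 (not isolated)
Conditions: (S)-3,3′-bis(2,4,6-triisopropylphenyl)-1,1′-binaphthyl-2,2′-diyl hydrogen phosphate (10 mol %), 4 Å MS, toluene, 0 °C → rt; aqueous work-up
Reagents that add atoms: none
Why: Chiral phosphoric acid-catalysed propargylation of an aldehyde: the allenylboronate adds through a closed six-membered SE2′ transition state, so only the homopropargylic alcohol forms, and the (S)-acid should direct attack to the Si face of the enal and so set 8S.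

Step 5
Reactants: 7 homopropargylic alcohol
Product: 8 triethylsilyl ether of 7
Conditions: TESCl, imidazole, DMAP (cat.), CH2Cl2, 0 °C
Reagents that add atoms: chlorotriethylsilane, CC[Si](Cl)(CC)CC
Why: Silyl ether formation at the secondary alcohol; triethylsilyl resists butyllithium and is later the one ether that dilute acid removes ahead of the two tert-butyldimethylsilyl ethers.

Step 6
Reactants: 8 terminal alkyne
Product: 11 (5S,6E,10Z)-12-(tert-butyldimethylsilyloxy)-6,10-dimethyl-5-(triethylsilyloxy)dodeca-6,10-dien-2-ynal, via lithium acetylide 9 (not isolated), via lithium hemiaminal alkoxide 10 (not isolated)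
Conditions: n-BuLi, THF, −78 °C; DMF, −78 → 0 °C; inverse quench into aq. KH2PO4/MTBE, 0 °C
Reagents that add atoms: N,N-dimethylformamide, CN(C)C=O
Why: Formylation of a lithium acetylide with DMF; the tetrahedral adduct persists until the buffered inverse quench, which should release the ynal without base-induced isomerisation to an allenal and without touching C8.

Step 7
Reactants: 12 2-methylfuran; 13 allylchlorodimethylsilane
Product: 15 allyl(dimethyl)(5-methylfuran-2-yl)silane, via 5-methyl-2-furyllithium 14 (not isolated)
Conditions: n-BuLi, THF, 0 °C → rt; then 13, −78 °C → rt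
Reagents that add atoms: none
Why: α-Lithiation of the furan at its free α-position, then nucleophilic substitution of chloride at silicon.

Step 8
Reactants: 15 allyl(dimethyl)(5-methylfuran-2-yl)silane
Product: 18 (E)-3-[dimethyl(5-methylfuran-2-yl)silyl]allylboronic acid pinacol ester, via silylallyllithium 16 (not isolated), via lithium borate complex 17 (not isolated)
Conditions: s-BuLi, TMEDA, THF, −78 °C; i-PrOBpin, −78 °C → rt; pH 7 aqueous work-up
Reagents that add atoms: 2-isopropoxy-4,4,5,5-tetramethyl-1,3,2-dioxaborolane, CC(C)OB1OC(C)(C)C(C)(C)O1
Why: Deprotonation gives the silyl-stabilised allyl anion, which borate esters trap at the carbon remote from silicon to give the E vinylsilane (the usual regiochemistry of such anions); the methyl group blocks the otherwise acidic furan α-position.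

Step 9
Reactants: 11 ynal; 18 (E)-γ-silylallyl pinacol boronate
Product: 20 (3R,4S,8S,9E,13Z)-15-(tert-butyldimethylsilyloxy)-3-[dimethyl(5-methylfuran-2-yl)silyl]-9,13-dimethyl-8-(triethylsilyloxy)pentadeca-1,9,13-trien-5-yn-4-ol (the (8S,12S,13R) anti-β-hydroxy allylsilane), via O-pinacolboryl ether 19 (not isolated)
Conditions: (R)-3,3′-bis(2,4,6-triisopropylphenyl)-1,1′-binaphthyl-2,2′-diyl hydrogen phosphate (5–10 mol %), 4 Å MS, toluene, −40 → −20 °C; aq. NaHCO3 work-up
Reagents that add atoms: none
Why: The phosphoric acid is expected to hydrogen-bond through P–OH to a pinacol oxygen of 18 while its phosphoryl oxygen contacts the formyl hydrogen, and the aldehyde then adds through a closed six-membered chair (Zimmerman–Traxler type) with allyl transposition, so that the former γ-carbon becomes C13, bonds to C12 and leaves the vinyl group C14=C15. The closest known reaction types are the chiral phosphoric acid-catalysed allyl- and crotylboration of aldehydes with pinacol boronates and the anti-selective addition of (E)-γ-silylallylboronates to aldehydes. No ring closes. C12 is controlled by the catalyst: the (R)-acid should expose the Re face of the ynal, which gives 12S, and the C8 centre, five atoms away, should exert no bias. C13 is controlled relative to C12 by the E geometry of 18, which places silicon equatorial in the chair and gives the anti (12S,13R) adduct. The step needs 1,2- over 1,4-addition (secured by the cyclic delivery from boron to the carbonyl oxygen), attack through the γ-carbon (inherent in the chair) and catalysed over background addition (helped by the low temperature and by acid activation of an unhindered, non-enolisable ynal). The anhydrous conditions and the low loading of a bulky acid should leave the furylsilane and both silyl ethers intact.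

Step 10
Reactants: 20 anti-β-hydroxy allylsilane
Product: 21 C12 tert-butyldimethylsilyl ether of 20
Conditions: TBSOTf, 2,6-lutidine, CH2Cl2, −78 °C
Reagents that add atoms: tert-butyldimethylsilyl trifluoromethanesulfonate, CC(C)(C)[Si](C)(C)OS(=O)(=O)C(F)(F)F
Why: Buffered silylation of the propargylic hydroxyl; capping the β-hydroxyl blocks Peterson elimination in step 11 and makes C12 the oxygen that stays masked during lactonisation and acetylation.

Step 11
Reactants: 21 bis-silyl ether allylsilane
Product: 23 (3R,4S,8S,9E,13Z)-4,15-bis(tert-butyldimethylsilyloxy)-9,13-dimethyl-8-(triethylsilyloxy)pentadeca-1,9,13-trien-5-yn-3-ol (C13 alcohol), via silyl trifluoroacetate 22 (not isolated)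
Conditions: TFA (2 equiv), CH2Cl2, 0 °C, 15 min; then KF, KHCO3, 30% aq. H2O2, THF/MeOH, 0 °C → rt
Reagents that add atoms: hydrogen peroxide, OO
Why: Tamao–Fleming oxidation: ipso-protonation of the very electron-rich 5-methylfuryl group should cleave the Si–furyl bond before acid attacks the allylsilane or the silyl ethers, and fluoride/peroxide then oxidises the activated silane with 1,2-migration of C13 from silicon to oxygen, that is with retention (13R) and without allylic transposition.

Step 12
Reactants: 23 homopropargylic alcohol
Product: 24 (3E,4S,5R)-4-(tert-butyldimethylsilyloxy)-3-[(3S,4E,8Z)-10-(tert-butyldimethylsilyloxy)-4,8-dimethyl-3-(triethylsilyloxy)deca-4,8-dien-1-ylidene]-5-vinyldihydrofuran-2(3H)-one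
Conditions: PdI2 (5 mol %), P(n-Bu)3 (10 mol %), CO (3 atm), MeCN, 65 °C
Reagents that add atoms: carbon monoxide, [C-]#[O+]
Why: Palladium-catalysed cyclocarbonylation of a homopropargylic alcohol: the C13 oxygen and CO form an alkoxycarbonyl complex of divalent palladium that adds syn across C10≡C11 in the exo mode, and protonolysis of the vinyl–palladium bond leaves the C10 hydrogen cis to C18, which is the E alkylidene; only the C13 hydroxyl is free, and C12 and C13 are not touched.

Step 13
Reactants: 24 vinyl lactone
Product: 25 (3E,4S,5R)-4-(tert-butyldimethylsilyloxy)-3-[(3S,4E,8Z)-10-(tert-butyldimethylsilyloxy)-4,8-dimethyl-3-(triethylsilyloxy)deca-4,8-dien-1-ylidene]-5-(2-methylprop-1-enyl)dihydrofuran-2(3H)-one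
Conditions: second-generation Hoveyda–Grubbs catalyst RuCl2(H2IMes)(=CH–C6H4-2-O-i-Pr) (5 mol %), 2-methyl-2-butene/CH2Cl2, 40 °C
Reagents that add atoms: 2-methylbut-2-ene, CC=C(C)C
Why: Olefin cross-metathesis: the monosubstituted vinyl group is the only alkene that should engage the ruthenium carbene quickly, the three trisubstituted alkenes (one of them electron-poor) are much slower, and the large excess of 2-methyl-2-butene delivers the isopropylidene terminus.

Step 14
Reactants: 25 fully silylated lactone
Product: 26 C8 alcohol (C1 and C12 tert-butyldimethylsilyl ethers retained)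
Conditions: PPTS (cat.), MeOH/CH2Cl2, 0 °C, stopped when the triethylsilyl ether is consumed
Reagents that add atoms: none
Why: Acid-catalysed methanolysis of a silyl ether; the triethylsilyl group is far more acid-labile than the primary and the hindered secondary tert-butyldimethylsilyl ethers, so only C8 should be freed.

Step 15
Reactants: 26 C8 alcohol
Product: 27 C8 acetate
Conditions: Ac2O, pyridine, DMAP (cat.), CH2Cl2, 0 °C → rt
Reagents that add atoms: acetic anhydride, CC(=O)OC(C)=O
Why: Acylation of the only free hydroxyl; the C8–O bond is not broken, so 8S is kept.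

Step 16
Reactants: 27 bis-silyl ether acetate
Product: 28 (2Z,6E,8S)-8-acetoxy diol with free C1 and C12 hydroxyls
Conditions: HF·pyridine, pyridine, THF, 0 °C → rt
Reagents that add atoms: none
Why: Fluoride-mediated desilylation under buffered acidic conditions should remove both tert-butyldimethylsilyl ethers without ester cleavage, acyl migration or base-induced reactions of the alkylidene lactone.

Step 17
Reactants: 28 diol; 29 angelic acid
Product: 30 CNP0201198.1
Conditions: PPh3, DIAD, THF, 0 °C
Reagents that add atoms: none
Why: Mitsunobu esterification: the primary allylic C1 hydroxyl should be activated as its alkoxyphosphonium ion far faster than the hindered ring hydroxyl at C12 and is displaced at carbon (SN2) by the angelate anion, so the acid is never activated at its carbonyl and the Z enoate should not isomerise.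

## Compound list

1 | nerol, (2Z)-3,7-dimethylocta-2,6-dien-1-ol | OC/C=C(/C)CCC=C(C)C | starting material
2 | neryl tert-butyldimethylsilyl ether | CC(C)(C)[Si](C)(C)OC/C=C(/C)CCC=C(C)C | intermediate
3 | (2E,6Z)-8-(tert-butyldimethylsilyloxy)-2,6-dimethylocta-2,6-dien-1-ol | CC(C)(C)[Si](C)(C)OC/C=C(/C)CC/C=C(\C)CO | intermediate
4 | (2E,6Z)-8-(tert-butyldimethylsilyloxy)-2,6-dimethylocta-2,6-dienal | CC(C)(C)[Si](C)(C)OC/C=C(/C)CC/C=C(\C)C=O | intermediate
5 | allenylboronic acid pinacol ester | C=C=CB1OC(C)(C)C(C)(C)O1 | starting material
6 | O-pinacolboryl ether of 7 | CC(C)(C)[Si](C)(C)OC/C=C(/C)CC/C=C(\C)[C@H](CC#C)OB1OC(C)(C)C(C)(C)O1 | intermediate (not isolated)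
7 | (4S,5E,9Z)-11-(tert-butyldimethylsilyloxy)-5,9-dimethylundeca-5,9-dien-1-yn-4-ol | CC(C)(C)[Si](C)(C)OC/C=C(/C)CC/C=C(\C)[C@H](CC#C)O | intermediate
8 | triethylsilyl ether of 7 | CC(C)(C)[Si](C)(C)OC/C=C(/C)CC/C=C(\C)[C@H](CC#C)O[Si](CC)(CC)CC | intermediate
9 | lithium acetylide of 8 | CC(C)(C)[Si](C)(C)OC/C=C(/C)CC/C=C(\C)[C@H](CC#C[Li])O[Si](CC)(CC)CC | intermediate (not isolated)
10 | lithium hemiaminal alkoxide (DMF adduct of 9) | CC(C)(C)[Si](C)(C)OC/C=C(/C)CC/C=C(\C)[C@H](CC#CC(O[Li])N(C)C)O[Si](CC)(CC)CC | intermediate (not isolated)
11 | (5S,6E,10Z)-12-(tert-butyldimethylsilyloxy)-6,10-dimethyl-5-(triethylsilyloxy)dodeca-6,10-dien-2-ynal (8S ynal, C1–C12) | CC(C)(C)[Si](C)(C)OC/C=C(/C)CC/C=C(\C)[C@H](CC#CC=O)O[Si](CC)(CC)CC | intermediate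
12 | 2-methylfuran | Cc1ccco1 | starting material
13 | allylchlorodimethylsilane | C=CC[Si](C)(C)Cl | starting material
14 | 5-methyl-2-furyllithium | Cc1ccc([Li])o1 | intermediate (not isolated)
15 | allyl(dimethyl)(5-methylfuran-2-yl)silane | Cc1ccc([Si](C)(C)CC=C)o1 | intermediate
16 | 1-[dimethyl(5-methylfuran-2-yl)silyl]allyllithium | Cc1ccc([Si](C)(C)C([Li])C=C)o1 | intermediate (not isolated)
17 | lithium isopropoxy(pinacolato){(E)-3-[dimethyl(5-methylfuran-2-yl)silyl]allyl}borate | Cc1ccc([Si](C)(C)/C=C/C[B-]2(OC(C)C)OC(C)(C)C(C)(C)O2)o1.[Li+] | intermediate (not isolated)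
18 | (E)-3-[dimethyl(5-methylfuran-2-yl)silyl]allylboronic acid pinacol ester | Cc1ccc([Si](C)(C)/C=C/CB2OC(C)(C)C(C)(C)O2)o1 | intermediate
19 | O-pinacolboryl ether of 20 | CC(C)(C)[Si](C)(C)OC/C=C(/C)CC/C=C(\C)[C@H](CC#C[C@H](OB1OC(C)(C)C(C)(C)O1)[C@H]([Si](C)(C)c1ccc(C)o1)C=C)O[Si](CC)(CC)CC | intermediate (not isolated)
20 | (3R,4S,8S,9E,13Z)-15-(tert-butyldimethylsilyloxy)-3-[dimethyl(5-methylfuran-2-yl)silyl]-9,13-dimethyl-8-(triethylsilyloxy)pentadeca-1,9,13-trien-5-yn-4-ol ((8S,12S,13R) anti-β-hydroxy allylsilane) | CC(C)(C)[Si](C)(C)OC/C=C(/C)CC/C=C(\C)[C@H](CC#C[C@H](O)[C@H]([Si](C)(C)c1ccc(C)o1)C=C)O[Si](CC)(CC)CC | intermediate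
21 | C12 tert-butyldimethylsilyl ether of 20 | CC(C)(C)[Si](C)(C)OC/C=C(/C)CC/C=C(\C)[C@H](CC#C[C@H](O[Si](C)(C)C(C)(C)C)[C@H]([Si](C)(C)c1ccc(C)o1)C=C)O[Si](CC)(CC)CC | intermediate
22 | C13 dimethylsilyl trifluoroacetate from 21 | CC(C)(C)[Si](C)(C)OC/C=C(/C)CC/C=C(\C)[C@H](CC#C[C@H](O[Si](C)(C)C(C)(C)C)[C@H]([Si](C)(C)OC(=O)C(F)(F)F)C=C)O[Si](CC)(CC)CC | intermediate (not isolated)
23 | (3R,4S,8S,9E,13Z)-4,15-bis(tert-butyldimethylsilyloxy)-9,13-dimethyl-8-(triethylsilyloxy)pentadeca-1,9,13-trien-5-yn-3-ol | CC(C)(C)[Si](C)(C)OC/C=C(/C)CC/C=C(\C)[C@H](CC#C[C@H](O[Si](C)(C)C(C)(C)C)[C@H](O)C=C)O[Si](CC)(CC)CC | intermediate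
24 | (3E,4S,5R)-4-(tert-butyldimethylsilyloxy)-3-[(3S,4E,8Z)-10-(tert-butyldimethylsilyloxy)-4,8-dimethyl-3-(triethylsilyloxy)deca-4,8-dien-1-ylidene]-5-vinyldihydrofuran-2(3H)-one | CC(C)(C)[Si](C)(C)OC/C=C(/C)CC/C=C(\C)[C@H](C/C=C1/C(=O)O[C@H](C=C)[C@H]1O[Si](C)(C)C(C)(C)C)O[Si](CC)(CC)CC | intermediate
25 | 5-(2-methylprop-1-enyl) analogue of 24 (C1 and C12 tert-butyldimethylsilyl, C8 triethylsilyl) | CC(C)(C)[Si](C)(C)OC/C=C(/C)CC/C=C(\C)[C@H](C/C=C1/C(=O)O[C@H](C=C(C)C)[C@H]1O[Si](C)(C)C(C)(C)C)O[Si](CC)(CC)CC | intermediate
26 | C8 alcohol from 25 | CC(C)(C)[Si](C)(C)OC/C=C(/C)CC/C=C(\C)[C@H](C/C=C1/C(=O)O[C@H](C=C(C)C)[C@H]1O[Si](C)(C)C(C)(C)C)O | intermediate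
27 | C8 acetate of 26 | CC(C)(C)[Si](C)(C)OC/C=C(/C)CC/C=C(\C)[C@H](C/C=C1/C(=O)O[C@H](C=C(C)C)[C@H]1O[Si](C)(C)C(C)(C)C)OC(C)=O | intermediate
28 | (8S) C8 acetate with free C1 and C12 hydroxyls (ring A 12S,13R; 2Z,6E,10E) | OC/C=C(/C)CC/C=C(\C)[C@H](C/C=C1/C(=O)O[C@H](C=C(C)C)[C@H]1O)OC(C)=O | intermediate
29 | angelic acid, (2Z)-2-methylbut-2-enoic acid | C/C=C(/C)C(=O)O | starting material
30 | CNP0201198.1, (2Z,6E,8S,10E)-8-acetoxy-10-[(4S,5R)-4-hydroxy-5-(2-methylprop-1-enyl)-2-oxodihydrofuran-3(2H)-ylidene]-3,7-dimethyldeca-2,6-dien-1-yl (2Z)-2-methylbut-2-enoate | C/C=C(/C)C(=O)OC/C=C(/C)CC/C=C(\C)[C@H](C/C=C1/C(=O)O[C@H](C=C(C)C)[C@H]1O)OC(C)=O | target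

## Step count and least certain steps

Total: 17 steps. Longest linear sequence: 15 steps (steps 1–6, then 9–17); the boronate branch is steps 7 and 8.

**Step 9 (key step).**
- What may go wrong: loss of catalyst control, because the uncatalysed addition of 18 to a very electrophilic ynal can compete; slow turnover, because the γ-silyl group lowers the nucleophilicity of 18 and because the acid-labile furyl–silicon bond could silylate and so deactivate the phosphoric acid; or an unexpected facial preference for an alkynyl aldehyde. As C8 is already fixed, any of these would show as formation of the (12R,13S) diastereomer.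
- Fallback (reagent control on boron in place of catalyst control): it sets out from 15 and 11 and returns at 20. Compound 15 is lithiated as in step 8, trapped with B(O-i-Pr)3 and hydrolysed with dilute aqueous acid to (E)-3-[dimethyl(5-methylfuran-2-yl)silyl]allylboronic acid F1. This is esterified with (S,S)-diisopropyl tartrate (MgSO4, Et2O) to the tartrate allylboronate F2; the tartrate enantiomer is the one expected to direct attack to the Re face. F2 and 11 (4 Å molecular sieves, toluene, −78 °C) should give the tartrate borate ester of the anti adduct F3 through the same chair, and aqueous work-up hydrolyses it to 20.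

**Step 11.**
- What may go wrong: loss of the C8 triethylsilyl ether (or of the primary silyl ether) in the acid stage, which would free a second homopropargylic hydroxyl before step 12; protodesilylation of the allylsilane itself with allyl shift; slow oxidation of a hindered secondary silane.
- Fallback (the acid-labile ether is exchanged for the final acetate before any strong acid is used): it sets out from 21 and returns at 27. PPTS in MeOH/CH2Cl2 at 0 °C frees the C8 alcohol F4, and Ac2O/pyridine/DMAP gives the C8 acetate F5. TFA then forms the silyl trifluoroacetate F6, which is oxidised with KF/KHCO3/H2O2 at 0 °C to the C13 alcohol F7. Cyclocarbonylation as in step 12 gives the vinyl lactone acetate F8; the catalyst rests as divalent palladium, and the secondary allylic acetate next to a trisubstituted alkene should ionise only slowly. Cross-metathesis as in step 13 then gives 27.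

**Step 12.**
- What may go wrong: slow addition of the alkoxycarbonyl–palladium unit to an internal alkyne flanked by a silyloxy-bearing carbon, with erosion of geometry if the vinylpalladium intermediate isomerises; ionisation or isomerisation of the allylic C13 carbinol or carbonylation of the vinyl group; loss of silyl ethers if hydrogen iodide accumulates.
- Fallback (stepwise hydrometalation, halogenation and carbonylative lactonisation): it sets out from 23 and returns at 24. Bu3SnH with PdCl2(PPh3)2 in THF at 0 °C should add syn with tin on C11, the alkyne carbon next to the oxygenated C12, to give the C11 tributylstannyl alkene F9. I2 in CH2Cl2 at 0 °C converts it with retention into the C11 iodoalkene F10. Pd(PPh3)4, CO (1 atm) and Et3N in MeCN at 60 °C then close ring A with retention of geometry to 24.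

**Step 8.**
- What may go wrong: competing deprotonation of the furan ring or of its methyl group, attack of the alkyllithium at silicon, or borylation next to silicon.
- Fallback (no carbanion next to silicon: hydrosilylation, then allylic borylation): it sets out from 12 (through 14) and returns at 18. Compound 14 is quenched with chlorodimethylsilane to dimethyl(5-methylfuran-2-yl)silane F11. Hydrosilylation of propargyl acetate with Pt2[(CH2=CHSiMe2)2O]3 (zerovalent platinum) and P(t-Bu)3 in THF should give, by syn addition with silicon at the terminal carbon, (E)-3-[dimethyl(5-methylfuran-2-yl)silyl]allyl acetate F12. Pd(dba)2 and bis(pinacolato)diboron in DMSO at 50 °C then replace the acetate by the boronate at the carbon remote from silicon to give 18.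

**Step 17.**
- What may go wrong: activation of the C12 hydroxyl as well (ester formation with inversion, or dehydration), or SN2′ attack on the allylic phosphonium ion; both would waste the most advanced intermediate.
- Fallback (C12 stays silylated while C1 is esterified): it sets out from 27 and returns at 30. Camphorsulfonic acid (cat.) in MeOH/CH2Cl2 at 0 °C removes only the primary silyl ether to give the C1 alcohol F13. Esterification with 29 under the conditions of step 17, or through the mixed anhydride of 29 with 2,4,6-trichlorobenzoyl chloride, now has a single hydroxyl to address and gives the 12-O-tert-butyldimethylsilyl ether of the target F14. HF·pyridine as in step 16 then gives 30.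

## Further compounds

F1 | step 9 | (E)-3-[dimethyl(5-methylfuran-2-yl)silyl]allylboronic acid | Cc1ccc([Si](C)(C)/C=C/CB(O)O)o1
F2 | step 9 | diisopropyl (4S,5S)-2-{(E)-3-[dimethyl(5-methylfuran-2-yl)silyl]allyl}-1,3,2-dioxaborolane-4,5-dicarboxylate | Cc1ccc([Si](C)(C)/C=C/CB2O[C@H](C(=O)OC(C)C)[C@@H](C(=O)OC(C)C)O2)o1
F3 | step 9 | tartrate borate ester of 20 (C12 oxygen bonded to boron) | CC(C)(C)[Si](C)(C)OC/C=C(/C)CC/C=C(\C)[C@H](CC#C[C@H](OB1O[C@H](C(=O)OC(C)C)[C@@H](C(=O)OC(C)C)O1)[C@H]([Si](C)(C)c1ccc(C)o1)C=C)O[Si](CC)(CC)CC
F4 | step 11 | C8 alcohol from 21 (C1 and C12 tert-butyldimethylsilyl, C13 furylsilyl) | CC(C)(C)[Si](C)(C)OC/C=C(/C)CC/C=C(\C)[C@H](CC#C[C@H](O[Si](C)(C)C(C)(C)C)[C@H]([Si](C)(C)c1ccc(C)o1)C=C)O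
F5 | step 11 | C8 acetate of F4 | CC(C)(C)[Si](C)(C)OC/C=C(/C)CC/C=C(\C)[C@H](CC#C[C@H](O[Si](C)(C)C(C)(C)C)[C@H]([Si](C)(C)c1ccc(C)o1)C=C)OC(C)=O
F6 | step 11 | C13 dimethylsilyl trifluoroacetate from F5 (not isolated) | CC(C)(C)[Si](C)(C)OC/C=C(/C)CC/C=C(\C)[C@H](CC#C[C@H](O[Si](C)(C)C(C)(C)C)[C@H]([Si](C)(C)OC(=O)C(F)(F)F)C=C)OC(C)=O
F7 | step 11 | C13 alcohol with C8 acetate | CC(C)(C)[Si](C)(C)OC/C=C(/C)CC/C=C(\C)[C@H](CC#C[C@H](O[Si](C)(C)C(C)(C)C)[C@H](O)C=C)OC(C)=O
F8 | step 11 | vinyl lactone with C8 acetate | CC(C)(C)[Si](C)(C)OC/C=C(/C)CC/C=C(\C)[C@H](C/C=C1/C(=O)O[C@H](C=C)[C@H]1O[Si](C)(C)C(C)(C)C)OC(C)=O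
F9 | step 12 | C11 tributylstannyl alkene from 23 (tin cis to the C10 hydrogen) | CC(C)(C)[Si](C)(C)OC/C=C(/C)CC/C=C(\C)[C@H](C/C=C(/[Sn](CCCC)(CCCC)CCCC)[C@H](O[Si](C)(C)C(C)(C)C)[C@H](O)C=C)O[Si](CC)(CC)CC
F10 | step 12 | C11 iodoalkene (iodine cis to the C10 hydrogen) | CC(C)(C)[Si](C)(C)OC/C=C(/C)CC/C=C(\C)[C@H](C/C=C(/I)[C@H](O[Si](C)(C)C(C)(C)C)[C@H](O)C=C)O[Si](CC)(CC)CC
F11 | step 8 | dimethyl(5-methylfuran-2-yl)silane | Cc1ccc([SiH](C)C)o1
F12 | step 8 | (E)-3-[dimethyl(5-methylfuran-2-yl)silyl]allyl acetate | Cc1ccc([Si](C)(C)/C=C/COC(C)=O)o1
F13 | step 17 | C1 alcohol with C8 acetate and C12 tert-butyldimethylsilyl ether | OC/C=C(/C)CC/C=C(\C)[C@H](C/C=C1/C(=O)O[C@H](C=C(C)C)[C@H]1O[Si](C)(C)C(C)(C)C)OC(C)=O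
F14 | step 17 | 12-O-tert-butyldimethylsilyl ether of 30 | C/C=C(/C)C(=O)OC/C=C(/C)CC/C=C(\C)[C@H](C/C=C1/C(=O)O[C@H](C=C(C)C)[C@H]1O[Si](C)(C)C(C)(C)C)OC(C)=O
A1 | alternative 1 | (2Z,6E)-3,7-dimethyl-8-oxoocta-2,6-dien-1-yl (2Z)-2-methylbut-2-enoate | C/C=C(/C)C(=O)OC/C=C(/C)CC/C=C(\C)C=O
A2 | alternative 1 | tert-butyl{[(4S,5R)-4-(tert-butyldimethylsilyloxy)-5-(2-methylprop-1-enyl)-3-vinyl-4,5-dihydrofuran-2-yl]oxy}dimethylsilane | C=CC1=C(O[Si](C)(C)C(C)(C)C)O[C@H](C=C(C)C)[C@H]1O[Si](C)(C)C(C)(C)C
A3 | alternative 1 | 8-O-desacetyl target with a tert-butyldimethylsilyl ether on the C12 hydroxyl | C/C=C(/C)C(=O)OC/C=C(/C)CC/C=C(\C)[C@H](C/C=C1/C(=O)O[C@H](C=C(C)C)[C@H]1O[Si](C)(C)C(C)(C)C)O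
A4 | alternative 2 | (Z)-iodoalkene C1–C11 with C18 as 4-methoxybenzyl ether, C8 acetate and C1 angelate | C/C=C(/C)C(=O)OC/C=C(/C)CC/C=C(\C)[C@H](C/C=C(/COCc1ccc(OC)cc1)I)OC(C)=O
A5 | alternative 2 | (2R)-2-(tert-butyldimethylsilyloxy)-4-methylpent-3-enal | O=C[C@H](O[Si](C)(C)C(C)(C)C)C=C(C)C
A6 | alternative 2 | seco-lactone, (12S,13R)-12-hydroxy-13-silyloxy compound with C18 as 4-methoxybenzyl ether | C/C=C(/C)C(=O)OC/C=C(/C)CC/C=C(\C)[C@H](C/C=C(/COCc1ccc(OC)cc1)[C@H](O)[C@H](O[Si](C)(C)C(C)(C)C)C=C(C)C)OC(C)=O
A7 | alternative 3 | tert-butyldimethyl{[(2Z)-3-methylpenta-2,4-dien-1-yl]oxy}silane | CC(C)(C)[Si](C)(C)OC/C=C(/C)C=C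
A8 | alternative 3 | 9-BBN adduct of A7 (boron on C5) | CC(C)(C)[Si](C)(C)OC/C=C(/C)CCB1C2CCCC1CCC2
A9 | alternative 3 | (E)-iodoalkene C6–C15 with ring A complete (C8 triethylsilyl, C12 tert-butyldimethylsilyl) | I/C=C(\C)[C@H](C/C=C1/C(=O)O[C@H](C=C(C)C)[C@H]1O[Si](C)(C)C(C)(C)C)O[Si](CC)(CC)CC
A10 | alternative 3 | fully silylated lactone (identical in structure with 25) | CC(C)(C)[Si](C)(C)OC/C=C(/C)CC/C=C(\C)[C@H](C/C=C1/C(=O)O[C@H](C=C(C)C)[C@H]1O[Si](C)(C)C(C)(C)C)O[Si](CC)(CC)CC
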